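The flavone is disconnected at the three bonds around the pyranone carbonyl, C4a–C4, C4–C3 and O1–C2. The feature exploited is that C4 of ring C sits between C4a of ring A and the C3–C2 unit while O1 is held on C8a, ortho to C4a; C4 can therefore arrive as carbon monoxide. One palladium-catalysed carbonylative alkyne annulation joins an o-iodophenol (ring A) to an arylacetylene (ring B) and closes ring C. The precursors are a 2-iodo-3,4-dimethoxy-5-silyloxyphenol, whose iodine is placed by directed ortho-lithiation, and the silyl-protected 3-oxy-4,5-dimethoxyphenylacetylene, both made from one aldehyde; fluoride then frees the two phenols.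

Key step: step 7

Remarks on the chemistry:
- Flavone numbering is used throughout (ring A = benzo ring C4a–C8a, ring C = pyranone, ring B = 2-aryl group).
- The two ortho carbons of the free ring A phenol differ only in whether a methoxy or a silyloxy group flanks them. The iodine is therefore introduced by cooperative directed metalation of a MOM ether and not by electrophilic substitution; this costs two routine steps.
- The enaminone that forms during the key step is drawn as its E isomer. Its geometry is without consequence, because the push–pull double bond is consumed in the ring closure.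

Step 1
Reactants: 1 3-hydroxy-4,5-dimethoxybenzaldehyde; 2 chlorotriisopropylsilane
Product: 3 3,4-dimethoxy-5-[(triisopropylsilyl)oxy]benzaldehyde
Conditions: TIPSCl, imidazole, DMF, rt
Reagents that add atoms: chlorotriisopropylsilane (2), CC(C)[Si](Cl)(C(C)C)C(C)C
Why: Imidazole-mediated O-silylation of the single free phenol is a standard protection, and the bulky triisopropylsilyl ether is chosen because it survives organolithium, mild acid, amine and palladium conditions, does not coordinate lithium, and leaves with fluoride at the end.

Step 2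
Reactants: 3 3,4-dimethoxy-5-[(triisopropylsilyl)oxy]benzaldehyde; 4 3-chloroperoxybenzoic acid (mCPBA)
Product: 6 3,4-dimethoxy-5-[(triisopropylsilyl)oxy]phenol, via aryl formate 5 (not isolated)
Conditions: mCPBA, CH2Cl2, 0 °C to rt; aq. Na2S2O3/NaHCO3 wash; then Et3N (cat.), MeOH, rt
Reagents that add atoms: 3-chloroperoxybenzoic acid (4), O=C(OO)c1cccc(Cl)c1
Why: Baeyer–Villiger oxidation of the electron-rich benzaldehyde proceeds with aryl migration to aryl formate 5, which amine-catalysed methanolysis cleaves at room temperature without harming the base-sensitive aryl silyl ether (an alkaline peroxide Dakin protocol is avoided because the ring has no free ortho or para hydroxyl and the silyl ether would not survive it).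

Step 3
Reactants: 6 3,4-dimethoxy-5-[(triisopropylsilyl)oxy]phenol; 7 chloromethyl methyl ether (MOMCl)
Product: 8 [2,3-dimethoxy-5-(methoxymethoxy)phenoxy]triisopropylsilane
Conditions: MOMCl, iPr2NEt, CH2Cl2, 0 °C to rt
Reagents that add atoms: chloromethyl methyl ether (7), COCCl
Why: O-Alkylation of the phenol with MOMCl and a hindered amine base (acetal protection) is routine and turns the oxygen destined to become O1 into a strong ortho-directing group.

Step 4
Reactants: 8 [2,3-dimethoxy-5-(methoxymethoxy)phenoxy]triisopropylsilane; 9 iodine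
Product: 11 [4-iodo-2,3-dimethoxy-5-(methoxymethoxy)phenoxy]triisopropylsilane, via aryllithium 10 (not isolated)
Conditions: n-BuLi, THF, 0 °C; then I2, THF, −78 °C to rt
Reagents that add atoms: iodine (9), II
Why: Directed ortho-metalation: the methoxymethoxy and methoxy groups cooperatively guide n-BuLi to the ring carbon between them (the future C4a) while the bulky, non-coordinating silyl ether blocks the other ortho carbon, so iodinolysis of aryllithium 10 places the iodine at a single, unambiguous position.

Step 5
Reactants: 11 [4-iodo-2,3-dimethoxy-5-(methoxymethoxy)phenoxy]triisopropylsilane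
Product: 12 2-iodo-3,4-dimethoxy-5-[(triisopropylsilyl)oxy]phenol
Conditions: HCl (1.25 M in MeOH), THF, rt to 40 °C
Reagents that add atoms: none
Why: Acid-catalysed acetal exchange with methanol (MOM ether cleavage) releases the phenol as dimethoxymethane leaves, under conditions mild enough for the aryl triisopropylsilyl ether and the aryl iodide to persist.

Step 6
Reactants: 3 3,4-dimethoxy-5-[(triisopropylsilyl)oxy]benzaldehyde; 13 dimethyl (1-diazo-2-oxopropyl)phosphonate
Product: 14 (5-ethynyl-2,3-dimethoxyphenoxy)triisopropylsilane
Conditions: K2CO3, MeOH/THF, 0 °C to rt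
Reagents that add atoms: dimethyl (1-diazo-2-oxopropyl)phosphonate (13), COP(=O)(OC)C(=[N+]=[N-])C(C)=O
Why: Ohira–Bestmann modification of the Seyferth–Gilbert homologation: methanolysis of 13 liberates the diazomethylphosphonate anion, which olefinates the non-enolisable aldehyde, and loss of N2 with a 1,2-hydrogen shift gives the terminal alkyne under conditions that aryl triisopropylsilyl ethers are expected to tolerate for the reaction time.

Step 7
Reactants: 12 2-iodo-3,4-dimethoxy-5-[(triisopropylsilyl)oxy]phenol; 14 (5-ethynyl-2,3-dimethoxyphenoxy)triisopropylsilane; 15 carbon monoxide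
Product: 18 2-{3,4-dimethoxy-5-[(triisopropylsilyl)oxy]phenyl}-5,6-dimethoxy-7-[(triisopropylsilyl)oxy]-4H-chromen-4-one, via hydroxyaryl ynone 16 (not isolated), via diethylamino enone 17 (not isolated)
Conditions: PdCl2(dppf) (5 mol %), Et2NH, CO (20 bar), 120 °C
Reagents that add atoms: carbon monoxide (15), [C-]#[O+]
Why: Zerovalent palladium, formed from PdCl2(dppf) under CO and amine, inserts into the C4a–I bond of 12, CO insertion gives the aroyl complex of divalent palladium, and amine-assisted transfer of the acetylide of 14 followed by reductive elimination delivers ynone 16 (bonds C4a–C4 and C4–C3). Diethylamine then adds to the ynone to give enaminone 17, and the C8a hydroxyl attacks C2 and expels the amine, so ring C closes by a 6-endo addition–elimination (formally 6-endo-dig on the ynone) that forms O1–C2. The closest known reaction type is the palladium-catalysed carbonylative Sonogashira coupling and cyclisation of o-iodophenols with terminal alkynes to flavones. No stereocentre is created. The step needs carbonylative over direct coupling (which would end in a 2-arylbenzofuran) and pyranone over 5-exo aurone closure: CO pressure and the chelating dppf ligand hold the acyl complex, the amine-derived enaminone makes C2 the only electrophilic carbon within reach of O1, and in the substrate the iodine at C4a ortho to the one free hydroxyl, with every other phenol silylated, fixes where the carbonyl and the ring oxygen go.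

Step 8
Reactants: 18 2-{3,4-dimethoxy-5-[(triisopropylsilyl)oxy]phenyl}-5,6-dimethoxy-7-[(triisopropylsilyl)oxy]-4H-chromen-4-one
Product: 19 7,5'-dihydroxy-5,6,3',4'-tetramethoxyflavone
Conditions: TBAF, AcOH, THF, 0 °C to rt
Reagents that add atoms: none
Why: Fluoride-mediated cleavage of both aryl Si–O bonds (buffered TBAF desilylation) unmasks the C7 and C5' hydroxyls in one operation while all four methyl ethers, including the chelation-prone C5 methoxy that a Lewis acid would attack, remain untouched.

Compound list
1 | 3-hydroxy-4,5-dimethoxybenzaldehyde | COc1cc(C=O)cc(O)c1OC | starting material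
2 | chlorotriisopropylsilane | CC(C)[Si](Cl)(C(C)C)C(C)C | starting material
3 | 3,4-dimethoxy-5-[(triisopropylsilyl)oxy]benzaldehyde | COc1cc(C=O)cc(O[Si](C(C)C)(C(C)C)C(C)C)c1OC | intermediate
4 | 3-chloroperoxybenzoic acid | O=C(OO)c1cccc(Cl)c1 | starting material
5 | 3,4-dimethoxy-5-[(triisopropylsilyl)oxy]phenyl formate | COc1cc(OC=O)cc(O[Si](C(C)C)(C(C)C)C(C)C)c1OC | intermediate
6 | 3,4-dimethoxy-5-[(triisopropylsilyl)oxy]phenol | COc1cc(O)cc(O[Si](C(C)C)(C(C)C)C(C)C)c1OC | intermediate
7 | chloromethyl methyl ether | COCCl | starting material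
8 | [2,3-dimethoxy-5-(methoxymethoxy)phenoxy]triisopropylsilane | COCOc1cc(OC)c(OC)c(O[Si](C(C)C)(C(C)C)C(C)C)c1 | intermediate
9 | iodine | II | starting material
10 | {2,3-dimethoxy-6-(methoxymethoxy)-4-[(triisopropylsilyl)oxy]phenyl}lithium | [Li]c1c(OCOC)cc(O[Si](C(C)C)(C(C)C)C(C)C)c(OC)c1OC | intermediate
11 | [4-iodo-2,3-dimethoxy-5-(methoxymethoxy)phenoxy]triisopropylsilane | COCOc1cc(O[Si](C(C)C)(C(C)C)C(C)C)c(OC)c(OC)c1I | intermediate
12 | 2-iodo-3,4-dimethoxy-5-[(triisopropylsilyl)oxy]phenol | COc1c(OC)c(O[Si](C(C)C)(C(C)C)C(C)C)cc(O)c1I | intermediate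
13 | dimethyl (1-diazo-2-oxopropyl)phosphonate | COP(=O)(OC)C(=[N+]=[N-])C(C)=O | starting material
14 | (5-ethynyl-2,3-dimethoxyphenoxy)triisopropylsilane | C#Cc1cc(OC)c(OC)c(O[Si](C(C)C)(C(C)C)C(C)C)c1 | intermediate
15 | carbon monoxide | [C-]#[O+] | starting material
16 | 3-{3,4-dimethoxy-5-[(triisopropylsilyl)oxy]phenyl}-1-{6-hydroxy-2,3-dimethoxy-4-[(triisopropylsilyl)oxy]phenyl}prop-2-yn-1-one | COc1cc(C#CC(=O)c2c(O)cc(O[Si](C(C)C)(C(C)C)C(C)C)c(OC)c2OC)cc(O[Si](C(C)C)(C(C)C)C(C)C)c1OC | intermediate
17 | (2E)-3-(diethylamino)-3-{3,4-dimethoxy-5-[(triisopropylsilyl)oxy]phenyl}-1-{6-hydroxy-2,3-dimethoxy-4-[(triisopropylsilyl)oxy]phenyl}prop-2-en-1-one | CCN(CC)/C(=C/C(=O)c1c(O)cc(O[Si](C(C)C)(C(C)C)C(C)C)c(OC)c1OC)c1cc(OC)c(OC)c(O[Si](C(C)C)(C(C)C)C(C)C)c1 | intermediate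
18 | 2-{3,4-dimethoxy-5-[(triisopropylsilyl)oxy]phenyl}-5,6-dimethoxy-7-[(triisopropylsilyl)oxy]-4H-chromen-4-one | COc1cc(-c2cc(=O)c3c(OC)c(OC)c(O[Si](C(C)C)(C(C)C)C(C)C)cc3o2)cc(O[Si](C(C)C)(C(C)C)C(C)C)c1OC | intermediate
19 | 7,5'-dihydroxy-5,6,3',4'-tetramethoxyflavone [7-hydroxy-2-(3-hydroxy-4,5-dimethoxyphenyl)-5,6-dimethoxy-4H-chromen-4-one] | COc1cc(-c2cc(=O)c3c(OC)c(OC)c(O)cc3o2)cc(O)c1OC | target

Total steps: 8. Longest linear sequence: 7 steps (steps 1, 2, 3, 4, 5, 7 and 8).

Steps most likely to fail

Step 7. Oxidative addition into the doubly ortho-substituted, electron-rich C–I bond may be slow. Direct coupling without CO uptake (ending in a benzofuran), capture of the acyl complex by diethylamine as an amide, or silyl loss at 120 °C could then erode the annulation. The fallback makes the same three bonds one after another with known reactions. It sets out from 8, which is lithiated as in step 4 to aryllithium 10 and quenched with DMF to give 2,3-dimethoxy-6-(methoxymethoxy)-4-[(triisopropylsilyl)oxy]benzaldehyde F1. Alkyne 14 is deprotonated with n-BuLi in THF at −78 °C to lithium {3,4-dimethoxy-5-[(triisopropylsilyl)oxy]phenyl}acetylide F2. Addition of F2 to F1 gives racemic 1-{2,3-dimethoxy-6-(methoxymethoxy)-4-[(triisopropylsilyl)oxy]phenyl}-3-{3,4-dimethoxy-5-[(triisopropylsilyl)oxy]phenyl}prop-2-yn-1-ol F3. Oxidation with MnO2 in CH2Cl2 gives 1-{2,3-dimethoxy-6-(methoxymethoxy)-4-[(triisopropylsilyl)oxy]phenyl}-3-{3,4-dimethoxy-5-[(triisopropylsilyl)oxy]phenyl}prop-2-yn-1-one F4. Methanolic HCl then removes the MOM group, and the fallback comes back to the route at 16, which diethylamine in ethanol closes to 18 by way of 17. Any material that already cyclises under the acid is 18 itself.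

Step 6. Homologation of the electron-rich aldehyde may be slow, and the carbonate/methanol medium could gradually cleave the aryl silyl ether, leaving a mixture of silylated and free phenolic alkyne. The fallback changes the order of events so that no silyl ether meets basic methanol. It sets out from 1, on which the Ohira–Bestmann reaction with 13 (excess K2CO3, MeOH, rt) is run on the free phenol to give 5-ethynyl-2,3-dimethoxyphenol F5. Silylation of F5 with 2 and imidazole in DMF comes back to the route at 14.

Step 4. Metalation may be incomplete, the alkyllithium may attack silicon, or the quench may over-iodinate. The fallback replaces metalation by electrophilic aromatic substitution. It sets out from phenol 6: N-iodosuccinimide in CH2Cl2 at 0 °C should iodinate ortho to the free hydroxyl on the side flanked by the methoxy group, away from the bulky silyl ether. This comes back to the route directly at 12 and bypasses 8 and 11. Because it rests on steric bias alone, the position of the iodine would have to be proven before the material is used. No compound outside the compound list is made (F0).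

Further compounds
F1 | step 7 | 2,3-dimethoxy-6-(methoxymethoxy)-4-[(triisopropylsilyl)oxy]benzaldehyde | O=Cc1c(OCOC)cc(O[Si](C(C)C)(C(C)C)C(C)C)c(OC)c1OC
F2 | step 7 | lithium {3,4-dimethoxy-5-[(triisopropylsilyl)oxy]phenyl}acetylide | [Li]C#Cc1cc(OC)c(OC)c(O[Si](C(C)C)(C(C)C)C(C)C)c1
F3 | step 7 | racemic 1-{2,3-dimethoxy-6-(methoxymethoxy)-4-[(triisopropylsilyl)oxy]phenyl}-3-{3,4-dimethoxy-5-[(triisopropylsilyl)oxy]phenyl}prop-2-yn-1-ol | COCOc1cc(O[Si](C(C)C)(C(C)C)C(C)C)c(OC)c(OC)c1C(O)C#Cc1cc(OC)c(OC)c(O[Si](C(C)C)(C(C)C)C(C)C)c1
F4 | step 7 | 1-{2,3-dimethoxy-6-(methoxymethoxy)-4-[(triisopropylsilyl)oxy]phenyl}-3-{3,4-dimethoxy-5-[(triisopropylsilyl)oxy]phenyl}prop-2-yn-1-one | COCOc1cc(O[Si](C(C)C)(C(C)C)C(C)C)c(OC)c(OC)c1C(=O)C#Cc1cc(OC)c(OC)c(O[Si](C(C)C)(C(C)C)C(C)C)c1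
F5 | step 6 | 5-ethynyl-2,3-dimethoxyphenol | C#Cc1cc(OC)c(OC)c(O)c1
F0 | step 4 | none | none
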